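The earlier runs and the new flask are calculated for substances that don't exist, noise included.

The last readings came at 30.0 h. By then 56% of the E remained in the south-east run and 58% in the north-west run, a gap within the scatter although X differed.

| flask | E | G | X | Z | remark | time |
|---|---|---|---|---|---|---|
| south-east | 0.57 M | 0.95 equiv | 0.50 equiv | 0.2 mol% | run made earlier |  |
| north-west | 0.57 M | 0.95 equiv | 1.1 equiv | 0.2 mol% | run made earlier |  |
| theta | 0.57 M | 0.950 equiv | 1.60 equiv | 0.2 mol% |  | 2.0 d |
| zeta | 0.57 M | 0.950 equiv | 0.800 equiv | 0.2 mol% |  | 2.0 d |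

| run | time / h | E / % | D / % |
|---|---|---|---|
| south-east | 2.50 | 96 | 4 |
| south-east | 4.00 | 92 | 6 |
| south-east | 6.00 | 89 | 10 |
| south-east | 10.0 | 86 | 15 |
| south-east | 15.0 | 79 | 24 |
| south-east | 20.0 | 71 | 28 |
| south-east | 30.0 | 56 | 40 |
| north-west | 2.00 | 95 | 0 |
| north-west | 5.00 | 89 | 9 |
| north-west | 10.0 | 85 | 14 |
| north-west | 15.0 | 77 | 18 |
| north-west | 20.0 | 73 | 25 |
| north-west | 25.0 | 62 | 34 |
| north-west | 30.0 | 58 | 40 |

(readings scatter by 1.5 percentage points)

- the numbers in the tables scatter with a standard deviation of 1.5 percentage points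

- part of the E that has reacted at the end, theta
- part of the E that has reacted at the end, zeta
- what raising the equivalents of X from its lowest to its highest value here does to the part of the E that has reacted (changes below 5 percentage points count as none) (it falls / no change / it rises)

I replaced each curve by its mean, taking the mean rate, the part of the charged E consumed per unit time up to the last reading:

E consumed by then, average of both runs = 43.0%

mean rate = 0.344 d⁻¹

held constant to the asked time: 68.8%

The weak link was that constant rate. The runs lost 22.0% in the first 15.0 h and 21 points in the next stretch, so no fall could be read. But G presumably fell as E did. Taking G one for one with E, and counting it per E charged, mean [G] up to the last reading was 0.735, while [G] at that reading was 0.520. I therefore scaled the mean rate by that ratio for the remaining time, a rough step: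

reacted at the end = 61.3%

I committed to that figure for both theta and zeta, with no change from X, accepting that theta's X lay beyond the range tried.

The forecast, higher than my figure, gave 64% for theta, 64% for zeta and no change: "Thus theta and zeta should match".

The flask gave 61.4% for theta, 62.0% for zeta and no change, a change of −0.58 points.

    E + Z ⇌ J (K = 44.0 M⁻¹, k = 4.93 M⁻¹ min⁻¹)
    G + J ⇌ Uj (K = 1.81 M⁻¹, k = 1.46 M⁻¹ min⁻¹)
    Uj ⇌ Q + Qa (K = 0.536 M, k = 11.8 min⁻¹)
    Qa → Z + D (k = 0.155 min⁻¹)
    E + Q ⇌ Ul, settled at all times (K = 5.20 M⁻¹)
    X + Q → Ez (k = 0.0901 M⁻¹ min⁻¹)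

Over 2.0 d, theta averaged 0.307 d⁻¹, less than the mean rate of 0.344 d⁻¹. Qa has a half-life of 0.075 h by its passing into Z + D alone, far shorter than 2.0 d, yet in theta it held 69.2% of the catalyst charged at 1.00 d and 55.1% at 2.00 d. In a neighbour flask with 1.60 equiv of G and all else as in theta, [G] after the constant-rate reckoning stays at 0.912, more than 0.735, so I applied no scaling and the mean rate gives 68.8%. That flask computed 69.7% reacted.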